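**Strategy.** Cembrane numbering is used (C1 carries the isopropyl group, C12 the methyl group and the ether oxygen). The oxolane ring O–C1–C14–C13–C12 is disconnected at C1–C14 and O–C12: C1 is a quaternary α-oxygenated carbon next to C2 (a masked carboxyl), and the vicinal oxygens on C11/C12 betray a C11–C12 epoxide. In one flask the dioxolanone enolate of (S)-2-hydroxyisovaleric acid is alkylated by an epoxy iodide at C14, the acylal is methanolysed and the freed C1 alkoxide opens the epoxide at C12 (5-exo, inversion), giving the cis-2,5-oxolane with C1, C11 and C12 set. The 14-membered ring is closed later at C6–C7 (Nozaki–Hiyama–Kishi).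

Key step: step 9

Remark: hydroxy ester 17 and hydroxy aldehyde 18 may rest partly as the bicyclic lactone or lactol formed with the C11 hydroxyl; these forms react as the open compounds drawn.

Step 1
Reactants: 1 tert-butyl(but-3-yn-1-yloxy)dimethylsilane
Product: 3 tert-butyl{[(3E)-4-iodo-3-methylbut-3-en-1-yl]oxy}dimethylsilane, via alkenylalane 2 (not isolated)
Conditions: Me3Al, Cp2ZrCl2 (cat.), CH2Cl2, 0 °C to rt; then I2, THF, −30 °C
Reagents that add atoms: trimethylaluminium C[Al](C)C; iodine II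
Why: Zirconium-catalysed syn-methylalumination of the terminal alkyne (Negishi carboalumination) places the methyl group on the internal carbon, and iodinolysis of the C–Al bond with retention should give the E-iodoalkene that becomes C11=C12.

Step 2
Reactants: 3 tert-butyl{[(3E)-4-iodo-3-methylbut-3-en-1-yl]oxy}dimethylsilane; 4 (4-iodobut-1-yn-1-yl)trimethylsilane
Product: 6 tert-butyldimethyl{[(3E)-3-methyl-8-(trimethylsilyl)oct-3-en-7-yn-1-yl]oxy}silane, via alkylzinc iodide 5 (not isolated)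
Conditions: 4, Zn dust, LiCl, THF, 40 °C; then 3, PdCl2(dppf) (cat.), THF, rt
Reagents that add atoms: none
Why: Negishi cross-coupling of a primary alkylzinc iodide with an alkenyl iodide forms the C10–C11 bond with retention of the E geometry, the silyl-capped alkyne staying inert.

Step 3
Reactants: 6 tert-butyldimethyl{[(3E)-3-methyl-8-(trimethylsilyl)oct-3-en-7-yn-1-yl]oxy}silane
Product: 7 tert-butyldimethyl{[(3E)-3-methyloct-3-en-7-yn-1-yl]oxy}silane
Conditions: K2CO3 (cat.), MeOH, rt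
Reagents that add atoms: none
Why: Base-catalysed methanolysis cleaves only the alkynyl C–Si bond, the silyl ether being stable to carbonate in methanol.

Step 4
Reactants: 7 tert-butyldimethyl{[(3E)-3-methyloct-3-en-7-yn-1-yl]oxy}silane
Product: 9 tert-butyl{[(3E,7E)-8-iodo-3,7-dimethylocta-3,7-dien-1-yl]oxy}dimethylsilane, via dienylalane 8 (not isolated)
Conditions: Me3Al, Cp2ZrCl2 (cat.), CH2Cl2, 0 °C to rt; then I2, THF, −30 °C
Reagents that add atoms: trimethylaluminium C[Al](C)C; iodine II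
Why: A second carboalumination–iodination acts only on the terminal alkyne (the trisubstituted alkene is inert) and should give the E-iodoalkene C7=C8 that carries the future C8 methyl group.

Step 5
Reactants: 9 tert-butyl{[(3E,7E)-8-iodo-3,7-dimethylocta-3,7-dien-1-yl]oxy}dimethylsilane
Product: 10 tert-butyl(2-{(2R,3R)-3-[(3E)-4-iodo-3-methylbut-3-en-1-yl]-2-methyloxiran-2-yl}ethoxy)dimethylsilane
Conditions: D-fructose-derived Shi ketone (0.3 equiv), Oxone (2KHSO5·KHSO4·K2SO4), K2CO3, Bu4NHSO4, MeCN/CH2(OMe)2/aq. buffer pH 10.5, 0 °C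
Reagents that add atoms: potassium peroxymonosulfate [K+].[O-]S(=O)(=O)OO
Why: Shi asymmetric epoxidation by the chiral dioxirane should attack the electron-rich trisubstituted C11=C12 alkene in preference to the electron-poor iodoalkene and, through the spiro transition state of the D-fructose-derived ketone, give the (R,R)-epoxide.

Step 6
Reactants: 10 tert-butyl(2-{(2R,3R)-3-[(3E)-4-iodo-3-methylbut-3-en-1-yl]-2-methyloxiran-2-yl}ethoxy)dimethylsilane
Product: 11 2-{(2R,3R)-3-[(3E)-4-iodo-3-methylbut-3-en-1-yl]-2-methyloxiran-2-yl}ethan-1-ol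
Conditions: Bu4NF, THF, 0 °C
Reagents that add atoms: none
Why: Fluoride cleaves the Si–O bond under non-acidic conditions that leave the trisubstituted epoxide and the iodoalkene untouched.

Step 7
Reactants: 11 2-{(2R,3R)-3-[(3E)-4-iodo-3-methylbut-3-en-1-yl]-2-methyloxiran-2-yl}ethan-1-ol
Product: 12 (2R,3R)-2-(2-iodoethyl)-3-[(3E)-4-iodo-3-methylbut-3-en-1-yl]-2-methyloxirane
Conditions: I2, PPh3, imidazole, CH2Cl2, 0 °C
Reagents that add atoms: iodine II
Why: Appel-type iodination converts the primary alcohol through its alkoxyphosphonium salt into the iodide, imidazole buffering the medium so that the epoxide should survive.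

Step 8
Reactants: 13 (2S)-2-hydroxy-3-methylbutanoic acid
Product: 14 (2S,5S)-2-tert-butyl-5-(propan-2-yl)-1,3-dioxolan-4-one
Conditions: (CH3)3CCHO, TsOH·H2O (cat.), H2SO4 (cat.), pentane, reflux, water separator; cis isomer purified by crystallisation or chromatography
Reagents that add atoms: 2,2-dimethylpropanal CC(C)(C)C=O
Why: Acid-catalysed acetalisation of the α-hydroxy acid should give mainly the cis-dioxolanone, whose acetal carbon stores the chirality for the later enolate alkylation (self-regeneration of stereocentres).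

Step 9
Reactants: 14 (2S,5S)-2-tert-butyl-5-(propan-2-yl)-1,3-dioxolan-4-one; 12 (2R,3R)-2-(2-iodoethyl)-3-[(3E)-4-iodo-3-methylbut-3-en-1-yl]-2-methyloxirane
Product: 17 methyl (2S,5S)-5-[(1R,4E)-1-hydroxy-5-iodo-4-methylpent-4-en-1-yl]-5-methyl-2-(propan-2-yl)oxolane-2-carboxylate, via alkylated dioxolanone 15 (not isolated), via epoxy hydroxy ester 16 (not isolated)
Conditions: 14 (1.1 equiv), LiN(iPr)2, THF, −78 °C; then 12, DMPU, −78 to −30 °C; then MeOH, NaOMe (cat.), 0 °C to rt; then camphorsulfonic acid (cat., to pH 3), rt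
Reagents that add atoms: methanol CO
Why: The lithium enolate of 14 is C-alkylated at C14 by the primary iodide of 12 (SN2) on the face anti to the tert-butyl group of the acetal, methoxide then opens the acylal to the methyl ester with loss of pivalaldehyde, and the freed C1 oxygen attacks C12 of the epoxide, the acid completing this closure. The closest known reaction types are the self-regeneration-of-stereocentres alkylation of 2-tert-butyl-1,3-dioxolan-4-one enolates and the hydroxy-epoxide cyclisation that forms the oxolane of incensole-type cembranoids. The oxolane ring closes in the 5-exo-tet mode at the tertiary epoxide carbon. C1 is controlled by the acetal stereocentre (the new C14 substituent takes the place of the former hydrogen, overall retention), C12 by inversion of the (R)-epoxide carbon to (S), and C11 is carried over unchanged from the epoxide. The step needs C- over O-alkylation and attack at the iodide rather than the epoxide, secured by the soft enolate and the primary iodide at −78 °C, and 5-exo over 6-endo opening, secured because the exo carbon is also the tertiary, cation-stabilising one. Since both ring centres are set independently and absolutely, the isopropyl and methyl groups should end up cis on the oxolane as the bridged target requires.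

Step 10
Reactants: 17 methyl (2S,5S)-5-[(1R,4E)-1-hydroxy-5-iodo-4-methylpent-4-en-1-yl]-5-methyl-2-(propan-2-yl)oxolane-2-carboxylate
Product: 18 (2S,5S)-5-[(1R,4E)-1-hydroxy-5-iodo-4-methylpent-4-en-1-yl]-5-methyl-2-(propan-2-yl)oxolane-2-carbaldehyde
Conditions: i-Bu2AlH (2.2 equiv), CH2Cl2, −78 °C; aq. KNaC4H4O6 work-up
Reagents that add atoms: none
Why: Partial reduction of the hindered α-alkoxy ester stops at the aldehyde stage because the tetrahedral aluminate next to the quaternary carbon is stable at −78 °C.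

Step 11
Reactants: 18 (2S,5S)-5-[(1R,4E)-1-hydroxy-5-iodo-4-methylpent-4-en-1-yl]-5-methyl-2-(propan-2-yl)oxolane-2-carbaldehyde; 19 ethyl (2E)-4-(diethoxyphosphoryl)-3-methylbut-2-enoate
Product: 20 ethyl (2E,4E)-5-{(2S,5S)-5-[(1R,4E)-1-hydroxy-5-iodo-4-methylpent-4-en-1-yl]-5-methyl-2-(propan-2-yl)oxolan-2-yl}-3-methylpenta-2,4-dienoate
Conditions: 19 (2.5 equiv), LiN(SiMe3)2, THF/DMPU, −78 to 0 °C; (2E,4E) isomer purified by chromatography
Reagents that add atoms: none
Why: The vinylogous Horner–Wadsworth–Emmons reaction of the small stabilised phosphonate anion tolerates the neopentyl aldehyde and should form the C2=C3 bond E and bring in C3–C6 with the C4 methyl group.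

Step 12
Reactants: 20 ethyl (2E,4E)-5-{(2S,5S)-5-[(1R,4E)-1-hydroxy-5-iodo-4-methylpent-4-en-1-yl]-5-methyl-2-(propan-2-yl)oxolan-2-yl}-3-methylpenta-2,4-dienoate
Product: 21 (2E,4E)-5-{(2S,5S)-5-[(1R,4E)-1-hydroxy-5-iodo-4-methylpent-4-en-1-yl]-5-methyl-2-(propan-2-yl)oxolan-2-yl}-3-methylpenta-2,4-dien-1-ol
Conditions: i-Bu2AlH (3.5 equiv), CH2Cl2, −78 °C
Reagents that add atoms: none
Why: 1,2-Reduction of the dienoate by the aluminium hydride gives the allylic alcohol without touching the diene or the iodoalkene.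

Step 13
Reactants: 21 (2E,4E)-5-{(2S,5S)-5-[(1R,4E)-1-hydroxy-5-iodo-4-methylpent-4-en-1-yl]-5-methyl-2-(propan-2-yl)oxolan-2-yl}-3-methylpenta-2,4-dien-1-ol
Product: 22 [(2R,3R)-3-{(E)-2-[(2S,5S)-5-[(1R,4E)-1-hydroxy-5-iodo-4-methylpent-4-en-1-yl]-5-methyl-2-(propan-2-yl)oxolan-2-yl]ethenyl}-3-methyloxiran-2-yl]methanol
Conditions: Ti(OiPr)4 (cat.), D-(−)-diethyl tartrate (cat.), t-BuOOH, 4 Å molecular sieves, CH2Cl2, −20 °C
Reagents that add atoms: tert-butyl hydroperoxide CC(C)(C)OO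
Why: Sharpless asymmetric epoxidation acts only on the C4=C5 alkene allylic to the primary alcohol, and D-(−)-tartrate should give the (2R,3R)-epoxy alcohol (as with geraniol), which fixes the C4–O bond in the configuration that becomes 4S.

Step 14
Reactants: 22 [(2R,3R)-3-{(E)-2-[(2S,5S)-5-[(1R,4E)-1-hydroxy-5-iodo-4-methylpent-4-en-1-yl]-5-methyl-2-(propan-2-yl)oxolan-2-yl]ethenyl}-3-methyloxiran-2-yl]methanol
Product: 23 (3S,4E)-5-{(2S,5S)-5-[(1R,4E)-1-hydroxy-5-iodo-4-methylpent-4-en-1-yl]-5-methyl-2-(propan-2-yl)oxolan-2-yl}-3-methylpent-4-ene-1,3-diol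
Conditions: NaAlH2(OCH2CH2OMe)2 (Red-Al), THF, 0 °C
Reagents that add atoms: none
Why: Intramolecular hydride delivery from the alkoxyaluminate opens the 2,3-epoxy alcohol at C5 to the 1,3-diol, so the C4–O bond and its configuration are retained as the tertiary allylic alcohol.

Step 15
Reactants: 23 (3S,4E)-5-{(2S,5S)-5-[(1R,4E)-1-hydroxy-5-iodo-4-methylpent-4-en-1-yl]-5-methyl-2-(propan-2-yl)oxolan-2-yl}-3-methylpent-4-ene-1,3-diol
Product: 24 (3S,4E)-3-hydroxy-5-{(2S,5S)-5-[(1R,4E)-1-hydroxy-5-iodo-4-methylpent-4-en-1-yl]-5-methyl-2-(propan-2-yl)oxolan-2-yl}-3-methylpent-4-enal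
Conditions: TEMPO (cat.), PhI(OAc)2, CH2Cl2, rt; used at once
Reagents that add atoms: none
Why: The oxoammonium oxidation is selective for the primary alcohol over the hindered secondary C11 and the tertiary C4 hydroxyl groups and is neutral enough to spare the β-hydroxy aldehyde.

Step 16
Reactants: 24 (3S,4E)-3-hydroxy-5-{(2S,5S)-5-[(1R,4E)-1-hydroxy-5-iodo-4-methylpent-4-en-1-yl]-5-methyl-2-(propan-2-yl)oxolan-2-yl}-3-methylpent-4-enal
Product: 25 (1S,2E,4S,7E,11R,12S)-1,12-epoxycembra-2,7-diene-4,6,11-triol (both C6 epimers)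
Conditions: CrCl2 (excess), NiCl2 (cat.), DMSO/THF, rt, slow addition at high dilution
Reagents that add atoms: none
Why: The Nozaki–Hiyama–Kishi reaction adds the alkenylchromium formed from the iodoalkene to the aldehyde chemoselectively in the presence of free hydroxyl groups and closes the 14-membered ring at C6–C7 with retention of the E geometry.

Step 17
Reactants: 25 (1S,2E,4S,7E,11R,12S)-1,12-epoxycembra-2,7-diene-4,6,11-triol (both C6 epimers)
Product: 26 (1S,2E,4S,7E,11R,12S)-1,12-epoxy-4,11-dihydroxycembra-2,7-dien-6-one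
Conditions: MnO2 (excess), CH2Cl2, rt
Reagents that add atoms: none
Why: MnO2 oxidises only the secondary allylic C6 alcohol, so both C6 epimers converge on one enone while the tertiary C4 and the non-allylic C11 hydroxyl groups stay.

Step 18
Reactants: 26 (1S,2E,4S,7E,11R,12S)-1,12-epoxy-4,11-dihydroxycembra-2,7-dien-6-one
Product: 27 (1S,2E,4S,8S,11R,12S)-1,12-epoxy-4,11-dihydroxycembr-2-en-6-one
Conditions: Cu(OAc)2·H2O (cat.), (R)-DTBM-SEGPHOS (cat.), (EtO)2MeSiH (1.2 equiv), t-BuOH, toluene, −20 °C; aq. NH4F work-up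
Reagents that add atoms: none
Why: Ligand-controlled copper hydride conjugate reduction of the E-β-methyl enone should set C8 by hydride delivery to one face and leave the isolated C2=C3 alkene alone, the (R)-ligand being proposed by analogy with acyclic enones and its antipode taken if a trial shows the opposite sense.

Step 19
Reactants: 27 (1S,2E,4S,8S,11R,12S)-1,12-epoxy-4,11-dihydroxycembr-2-en-6-one
Product: 28 (1S,2E,4S,8S,11R,12S)-1,12-epoxy-4-hydroxy-6-oxocembr-2-en-11-yl formate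
Conditions: HCO2H, DCC, DMAP (cat.), CH2Cl2, 0 °C
Reagents that add atoms: formic acid O=CO
Why: Steglich formylation with the smallest acyl donor should esterify the secondary C11 alcohol with retention and leave the tertiary C4 alcohol unreacted.

**Compound list**

1 | tert-butyl(but-3-yn-1-yloxy)dimethylsilane | C#CCCO[Si](C)(C)C(C)(C)C | starting material
2 | {(1E)-4-[(tert-butyldimethylsilyl)oxy]-2-methylbut-1-en-1-yl}dimethylaluminium | C[Al](C)/C=C(C)/CCO[Si](C)(C)C(C)(C)C | intermediate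
3 | tert-butyl{[(3E)-4-iodo-3-methylbut-3-en-1-yl]oxy}dimethylsilane | I/C=C(C)/CCO[Si](C)(C)C(C)(C)C | intermediate
4 | (4-iodobut-1-yn-1-yl)trimethylsilane | C[Si](C)(C)C#CCCI | starting material
5 | [4-(trimethylsilyl)but-3-yn-1-yl]zinc iodide | C[Si](C)(C)C#CCC[Zn]I | intermediate
6 | tert-butyldimethyl{[(3E)-3-methyl-8-(trimethylsilyl)oct-3-en-7-yn-1-yl]oxy}silane | C[Si](C)(C)C#CCC/C=C(C)/CCO[Si](C)(C)C(C)(C)C | intermediate
7 | tert-butyldimethyl{[(3E)-3-methyloct-3-en-7-yn-1-yl]oxy}silane | C#CCC/C=C(C)/CCO[Si](C)(C)C(C)(C)C | intermediate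
8 | {(1E,5E)-8-[(tert-butyldimethylsilyl)oxy]-2,6-dimethylocta-1,5-dien-1-yl}dimethylaluminium | C[Al](C)/C=C(C)/CC/C=C(C)/CCO[Si](C)(C)C(C)(C)C | intermediate
9 | tert-butyl{[(3E,7E)-8-iodo-3,7-dimethylocta-3,7-dien-1-yl]oxy}dimethylsilane | I/C=C(C)/CC/C=C(C)/CCO[Si](C)(C)C(C)(C)C | intermediate
10 | tert-butyl(2-{(2R,3R)-3-[(3E)-4-iodo-3-methylbut-3-en-1-yl]-2-methyloxiran-2-yl}ethoxy)dimethylsilane | I/C=C(C)/CC[C@H]1O[C@]1(C)CCO[Si](C)(C)C(C)(C)C | intermediate
11 | 2-{(2R,3R)-3-[(3E)-4-iodo-3-methylbut-3-en-1-yl]-2-methyloxiran-2-yl}ethan-1-ol | I/C=C(C)/CC[C@H]1O[C@]1(C)CCO | intermediate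
12 | (2R,3R)-2-(2-iodoethyl)-3-[(3E)-4-iodo-3-methylbut-3-en-1-yl]-2-methyloxirane | I/C=C(C)/CC[C@H]1O[C@]1(C)CCI | intermediate
13 | (2S)-2-hydroxy-3-methylbutanoic acid | CC(C)[C@H](O)C(=O)O | starting material
14 | (2S,5S)-2-tert-butyl-5-(propan-2-yl)-1,3-dioxolan-4-one | CC(C)[C@@H]1O[C@H](C(C)(C)C)OC1=O | intermediate
15 | (2S,5S)-2-tert-butyl-5-(2-{(2R,3R)-3-[(3E)-4-iodo-3-methylbut-3-en-1-yl]-2-methyloxiran-2-yl}ethyl)-5-(propan-2-yl)-1,3-dioxolan-4-one | CC(C)[C@]1(CC[C@@]2(C)O[C@@H]2CC/C(C)=C/I)O[C@H](C(C)(C)C)OC1=O | intermediate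
16 | methyl (2S)-2-hydroxy-4-{(2R,3R)-3-[(3E)-4-iodo-3-methylbut-3-en-1-yl]-2-methyloxiran-2-yl}-2-(propan-2-yl)butanoate | CC(C)[C@@](O)(CC[C@@]1(C)O[C@@H]1CC/C(C)=C/I)C(=O)OC | intermediate
17 | methyl (2S,5S)-5-[(1R,4E)-1-hydroxy-5-iodo-4-methylpent-4-en-1-yl]-5-methyl-2-(propan-2-yl)oxolane-2-carboxylate | CC(C)[C@]1(C(=O)OC)CC[C@@](C)([C@H](O)CC/C(C)=C/I)O1 | intermediate
18 | (2S,5S)-5-[(1R,4E)-1-hydroxy-5-iodo-4-methylpent-4-en-1-yl]-5-methyl-2-(propan-2-yl)oxolane-2-carbaldehyde | CC(C)[C@]1(C=O)CC[C@@](C)([C@H](O)CC/C(C)=C/I)O1 | intermediate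
19 | ethyl (2E)-4-(diethoxyphosphoryl)-3-methylbut-2-enoate | CCOC(=O)/C=C(\C)CP(=O)(OCC)OCC | starting material
20 | ethyl (2E,4E)-5-{(2S,5S)-5-[(1R,4E)-1-hydroxy-5-iodo-4-methylpent-4-en-1-yl]-5-methyl-2-(propan-2-yl)oxolan-2-yl}-3-methylpenta-2,4-dienoate | CCOC(=O)/C=C(C)/C=C/[C@@]1(C(C)C)CC[C@@](C)([C@H](O)CC/C(C)=C/I)O1 | intermediate
21 | (2E,4E)-5-{(2S,5S)-5-[(1R,4E)-1-hydroxy-5-iodo-4-methylpent-4-en-1-yl]-5-methyl-2-(propan-2-yl)oxolan-2-yl}-3-methylpenta-2,4-dien-1-ol | OC/C=C(C)/C=C/[C@@]1(C(C)C)CC[C@@](C)([C@H](O)CC/C(C)=C/I)O1 | intermediate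
22 | [(2R,3R)-3-{(E)-2-[(2S,5S)-5-[(1R,4E)-1-hydroxy-5-iodo-4-methylpent-4-en-1-yl]-5-methyl-2-(propan-2-yl)oxolan-2-yl]ethenyl}-3-methyloxiran-2-yl]methanol | OC[C@H]2O[C@]2(C)/C=C/[C@@]1(C(C)C)CC[C@@](C)([C@H](O)CC/C(C)=C/I)O1 | intermediate
23 | (3S,4E)-5-{(2S,5S)-5-[(1R,4E)-1-hydroxy-5-iodo-4-methylpent-4-en-1-yl]-5-methyl-2-(propan-2-yl)oxolan-2-yl}-3-methylpent-4-ene-1,3-diol | OCC[C@](C)(O)/C=C/[C@@]1(C(C)C)CC[C@@](C)([C@H](O)CC/C(C)=C/I)O1 | intermediate
24 | (3S,4E)-3-hydroxy-5-{(2S,5S)-5-[(1R,4E)-1-hydroxy-5-iodo-4-methylpent-4-en-1-yl]-5-methyl-2-(propan-2-yl)oxolan-2-yl}-3-methylpent-4-enal | O=CC[C@](C)(O)/C=C/[C@@]1(C(C)C)CC[C@@](C)([C@H](O)CC/C(C)=C/I)O1 | intermediate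
25 | (1S,2E,4S,7E,11R,12S)-1,12-epoxycembra-2,7-diene-4,6,11-triol (both C6 epimers) | CC(C)[C@]12/C=C/[C@@](C)(O)CC(O)/C=C(C)/CC[C@@H](O)[C@](C)(CC1)O2 | intermediate
26 | (1S,2E,4S,7E,11R,12S)-1,12-epoxy-4,11-dihydroxycembra-2,7-dien-6-one | CC(C)[C@]12/C=C/[C@@](C)(O)CC(=O)/C=C(C)/CC[C@@H](O)[C@](C)(CC1)O2 | intermediate
27 | (1S,2E,4S,8S,11R,12S)-1,12-epoxy-4,11-dihydroxycembr-2-en-6-one | CC(C)[C@]12/C=C/[C@@](C)(O)CC(=O)C[C@@H](C)CC[C@@H](O)[C@](C)(CC1)O2 | intermediate
28 | (1S,2E,4S,8S,11R,12S)-1,12-epoxy-4-hydroxy-6-oxocembr-2-en-11-yl formate | CC(C)[C@]12/C=C/[C@@](C)(O)CC(=O)C[C@@H](C)CC[C@@H](OC=O)[C@](C)(CC1)O2 | target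

**Count.** Total: 19 steps. Longest linear sequence: 18 steps (steps 1–7 and 9–19, from 1 to 28).

**Steps most likely to fail**

1. Step 9. The hindered tetrasubstituted enolate may be alkylated too slowly by the unactivated primary iodide. Base-induced loss of the epoxide (elimination or methoxide opening) and thermal decay of the enolate may then compete, and the oxolane may not close cleanly in the flask. Fallback: the epoxide is introduced only after the C1–C14 bond exists. It sets out from 9 and 14. Bu4NF frees (3E,7E)-8-iodo-3,7-dimethylocta-3,7-dien-1-ol F1, and I2/PPh3/imidazole gives (1E,5E)-1,8-diiodo-2,6-dimethylocta-1,5-diene F2. F2 has no epoxide and tolerates HMPA and warming in the alkylation of the enolate of 14, which gives (2S,5S)-2-tert-butyl-5-[(3E,7E)-8-iodo-3,7-dimethylocta-3,7-dien-1-yl]-5-(propan-2-yl)-1,3-dioxolan-4-one F3. NaOMe/MeOH releases methyl (2S,5E,9E)-2-hydroxy-10-iodo-5,9-dimethyl-2-(propan-2-yl)deca-5,9-dienoate F4. Shi epoxidation of F4 with the same ketone then gives 16, which closes on mild acid treatment, and the route is rejoined at 17.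

2. Step 18. The conformation of the macrocycle may override the ligand, so that hydride is delivered to C8 with low or reversed facial selectivity, and excess silane may over-reduce the ketone. Fallback: the alkene is hydrogenated at the allylic alcohol stage instead. It sets out from 25. Iridium-catalysed asymmetric hydrogenation ([Ir(cod)(PHOX)]BArF, H2, CH2Cl2) of the trisubstituted C7=C8 alkene should leave the C2=C3 alkene, which is shielded by two fully substituted carbons. It gives (1S,2E,4S,8S,11R,12S)-1,12-epoxycembr-2-ene-4,6,11-triol F5 as C6 epimers. The oxoammonium salt 4-acetamido-2,2,6,6-tetramethyl-1-oxopiperidinium tetrafluoroborate then oxidises the unhindered C6 carbinol in preference to the neopentyl-type C11 carbinol, and the route is rejoined at 27.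

3. Step 16 (with the aldehyde from step 15). The β-hydroxy aldehyde 24 may undergo retro-aldol cleavage or dehydration before or during the slow high-dilution ring closure, and oligomers may form. Fallback: the C4 oxygen is carried through the ring closure as the epoxide and unmasked afterwards. It sets out from 22. TEMPO/PhI(OAc)2 gives (2S,3R)-3-{(E)-2-[(2S,5S)-5-[(1R,4E)-1-hydroxy-5-iodo-4-methylpent-4-en-1-yl]-5-methyl-2-(propan-2-yl)oxolan-2-yl]ethenyl}-3-methyloxirane-2-carbaldehyde F6, which cannot undergo retro-aldol cleavage. Nozaki–Hiyama–Kishi closure gives (1S,2E,4R,5R,7E,11R,12S)-1,12:4,5-diepoxycembra-2,7-diene-6,11-diol F7 as C6 epimers, and MnO2 gives (1S,2E,4R,5S,7E,11R,12S)-1,12:4,5-diepoxy-11-hydroxycembra-2,7-dien-6-one F8. SmI2 (THF/MeOH, −90 °C) then cleaves the C5–O bond of the α,β-epoxy ketone with retention at C4, and the route is rejoined at 26.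

Further compounds
F1 | step 9 | (3E,7E)-8-iodo-3,7-dimethylocta-3,7-dien-1-ol | I/C=C(C)/CC/C=C(C)/CCO
F2 | step 9 | (1E,5E)-1,8-diiodo-2,6-dimethylocta-1,5-diene | I/C=C(C)/CC/C=C(C)/CCI
F3 | step 9 | (2S,5S)-2-tert-butyl-5-[(3E,7E)-8-iodo-3,7-dimethylocta-3,7-dien-1-yl]-5-(propan-2-yl)-1,3-dioxolan-4-one | CC(C)[C@]1(CC/C(C)=C/CC/C(C)=C/I)O[C@H](C(C)(C)C)OC1=O
F4 | step 9 | methyl (2S,5E,9E)-2-hydroxy-10-iodo-5,9-dimethyl-2-(propan-2-yl)deca-5,9-dienoate | CC(C)[C@@](O)(CC/C(C)=C/CC/C(C)=C/I)C(=O)OC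
F5 | step 18 | (1S,2E,4S,8S,11R,12S)-1,12-epoxycembr-2-ene-4,6,11-triol (both C6 epimers) | CC(C)[C@]12/C=C/[C@@](C)(O)CC(O)C[C@@H](C)CC[C@@H](O)[C@](C)(CC1)O2
F6 | step 16 | (2S,3R)-3-{(E)-2-[(2S,5S)-5-[(1R,4E)-1-hydroxy-5-iodo-4-methylpent-4-en-1-yl]-5-methyl-2-(propan-2-yl)oxolan-2-yl]ethenyl}-3-methyloxirane-2-carbaldehyde | O=C[C@H]2O[C@]2(C)/C=C/[C@@]1(C(C)C)CC[C@@](C)([C@H](O)CC/C(C)=C/I)O1
F7 | step 16 | (1S,2E,4R,5R,7E,11R,12S)-1,12:4,5-diepoxycembra-2,7-diene-6,11-diol (both C6 epimers) | CC(C)[C@]12/C=C/[C@@]3(C)O[C@@H]3C(O)/C=C(C)/CC[C@@H](O)[C@](C)(CC1)O2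
F8 | step 16 | (1S,2E,4R,5S,7E,11R,12S)-1,12:4,5-diepoxy-11-hydroxycembra-2,7-dien-6-one | CC(C)[C@]12/C=C/[C@@]3(C)O[C@@H]3C(=O)/C=C(C)/CC[C@@H](O)[C@](C)(CC1)O2
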